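**Plan**

- Retrosynthesis: the two C–O bonds at the spiro acylal carbon of ring A (the enedione ring fused to the dimethylpyran) are cut first, giving a caged hydroxy acid and a prenylated hydroxy-chromenequinone. The cage is then cut at the quaternary carbon beside its ketone, breaking the tetrahydrofuran O–C bond and the bond to the prenyl CH2 together. The remaining bicyclo[2.2.2]octenone is cut at the two bridgehead bonds of its acrylate bridge.
- Enabling feature: that quaternary carbon is alpha to the cage ketone, is the ring carbon bonded to the tetrahydrofuran oxygen and carries the prenyl CH2. This is the pattern left by a [2,3]-shift of an allyl oxonium ylide formed on a ketone alpha carbon, with a 1,1-dimethylallyl ether supplying both oxygen and prenyl.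
- Forward: a 4-substituted cyclohexanone carrying the di-tertiary allyl ether is desymmetrised, oxidised to a 1,3-dione and turned into a tris(silyloxy)diene. Diels–Alder reaction with methyl propiolate builds the bicyclo[2.2.2]octene; diazo transfer and the rhodium carbenoid step close the tetrahydrofuran. The dioxinone spiro ring is closed last, after acylation of the separately made chromenequinone.
- Stereochemistry: the ring carbon bearing the ether side chain comes from a chiral lithium amide deprotonation. Both bridgeheads follow from Diels–Alder addition anti to that side chain. The quaternary carbon is fixed by the geometry of the ylide. The two ring A centres are left to thermodynamic control in the last ring closure.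

Key step: step 13

Remark 1: the sense of the chiral-base deprotonation in step 5 is taken to follow that of 4-tert-butylcyclohexanone; if the opposite enol silane forms, the antipodal amide is used.
Remark 2: the configurations at the spiro acylal carbon and the neighbouring prenyl-bearing carbon of ring A are taken to be the thermodynamically preferred ones, reachable by ring–chain and keto–enol equilibration.

**Route**

Step 1
Reactants: 1 ethyl 1,4-dioxaspiro[4.5]decane-8-carboxylate; 2 methylmagnesium bromide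
Product: 3 2-(1,4-dioxaspiro[4.5]decan-8-yl)propan-2-ol
Conditions: MeMgBr (3 equiv), THF, 0 to 23 °C; aq. NH4Cl
Reagents that add atoms: none
Why: Twofold Grignard addition to the ester should give the tertiary carbinol while the dioxolane keeps the ring carbonyl masked.

Step 2
Reactants: 3 2-(1,4-dioxaspiro[4.5]decan-8-yl)propan-2-ol; 4 3-chloro-3-methylbut-1-yne
Product: 5 8-{2-[(2-methylbut-3-yn-2-yl)oxy]propan-2-yl}-1,4-dioxaspiro[4.5]decane
Conditions: KH (1.5 equiv), 18-crown-6 (cat.), THF, 0 °C; then 4 (3 equiv), 0 to 23 °C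
Reagents that add atoms: none
Why: Base-mediated propargylic etherification of a tertiary propargylic chloride (Hennion zwitterion–carbene pathway), in which the alkoxide strips HCl from 4 and captures the resulting dimethylallenylidene at its tertiary carbon, a path open to tertiary alkoxides because no backside displacement is involved.

Step 3
Reactants: 5 8-{2-[(2-methylbut-3-yn-2-yl)oxy]propan-2-yl}-1,4-dioxaspiro[4.5]decane
Product: 6 4-{2-[(2-methylbut-3-yn-2-yl)oxy]propan-2-yl}cyclohexan-1-one
Conditions: 1 M HCl, THF, 23 °C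
Reagents that add atoms: water, O
Why: Acid-catalysed ketal hydrolysis, placed before the alkyne reduction because a tert-alkyl propargylic ether should survive dilute aqueous acid better than the allylic ether made next.

Step 4
Reactants: 6 4-{2-[(2-methylbut-3-yn-2-yl)oxy]propan-2-yl}cyclohexan-1-one
Product: 7 4-{2-[(2-methylbut-3-en-2-yl)oxy]propan-2-yl}cyclohexan-1-one
Conditions: H2 (1 atm), Pd/CaCO3 poisoned with Pb(OAc)2 (Lindlar catalyst), quinoline, EtOAc, 23 °C
Reagents that add atoms: none
Why: Lindlar semihydrogenation of the terminal alkyne should stop at the vinyl group and so deliver the 1,1-dimethylallyl ether.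

Step 5
Reactants: 7 4-{2-[(2-methylbut-3-en-2-yl)oxy]propan-2-yl}cyclohexan-1-one
Product: 8 (R)-trimethyl[(4-{2-[(2-methylbut-3-en-2-yl)oxy]propan-2-yl}cyclohex-1-en-1-yl)oxy]silane
Conditions: LiN[(S)-CHMePh]2 (from (S,S)-bis(1-phenylethyl)amine and n-BuLi), Me3SiCl (in situ quench), THF, −78 °C
Reagents that add atoms: chlorotrimethylsilane, C[Si](C)(C)Cl
Why: Enantioselective deprotonation of the prochiral ketone by a chiral lithium amide with internal silyl trapping (Simpkins desymmetrisation) should remove one of the two enantiotopic axial alpha protons and so set the ring carbon that bears the ether side chain, any shortfall in enantiomeric purity being made up by crystallisation of a later solid intermediate.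

Step 6
Reactants: 8 (R)-trimethyl[(4-{2-[(2-methylbut-3-en-2-yl)oxy]propan-2-yl}cyclohex-1-en-1-yl)oxy]silane
Product: 9 (R)-4-{2-[(2-methylbut-3-en-2-yl)oxy]propan-2-yl}cyclohex-2-en-1-one
Conditions: Pd(OAc)2 (10 mol %), O2 (1 atm), DMSO, 23 °C
Reagents that add atoms: none
Why: Saegusa–Ito oxidation of the silyl enol ether should place the enone double bond on the side chosen in step 5 without touching the gamma stereocentre or the isolated vinyl group.

Step 7
Reactants: 9 (R)-4-{2-[(2-methylbut-3-en-2-yl)oxy]propan-2-yl}cyclohex-2-en-1-one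
Product: 11 (4R)-4-{2-[(2-methylbut-3-en-2-yl)oxy]propan-2-yl}-6-[(triethylsilyl)oxy]cyclohex-2-en-1-one as a mixture of C6 epimers, via silyl dienol ether 10 (not isolated)
Conditions: LiN(i-Pr)2 (1.1 equiv), THF, −78 °C; Et3SiCl, −78 to 0 °C; then mCPBA, NaHCO3, CH2Cl2, −20 °C
Reagents that add atoms: chlorotriethylsilane, CC[Si](Cl)(CC)CC; 3-chloroperoxybenzoic acid, OOC(=O)c1cccc(Cl)c1
Why: Kinetic alpha' deprotonation of the enone and Rubottom oxidation of the cross-conjugated silyl dienol ether, with the silyl group moving to the new oxygen, should install the oxygen of the future bridgehead next to the cage ketone; its configuration is irrelevant because this carbon becomes trigonal again in step 10.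

Step 8
Reactants: 11 (4R)-4-{2-[(2-methylbut-3-en-2-yl)oxy]propan-2-yl}-6-[(triethylsilyl)oxy]cyclohex-2-en-1-one
Product: 12 (5R)-5-{2-[(2-methylbut-3-en-2-yl)oxy]propan-2-yl}-3-[(triethylsilyl)oxy]-7-oxabicyclo[4.1.0]heptan-2-one (epoxide expected anti to the side chain; C3 epimers)
Conditions: t-BuOOH, DBU, CH2Cl2, 0 to 23 °C
Reagents that add atoms: tert-butyl hydroperoxide, CC(C)(C)OO
Why: Weitz–Scheffer nucleophilic epoxidation should attack only the electron-poor enone double bond and leave the vinyl terminus alone; the epoxide configuration is erased in step 9.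

Step 9
Reactants: 12 (5R)-5-{2-[(2-methylbut-3-en-2-yl)oxy]propan-2-yl}-3-[(triethylsilyl)oxy]-7-oxabicyclo[4.1.0]heptan-2-one
Product: 13 (4S)-4-{2-[(2-methylbut-3-en-2-yl)oxy]propan-2-yl}-6-[(triethylsilyl)oxy]cyclohexane-1,3-dione (C6 epimers)
Conditions: Pd(PPh3)4 (5 mol %), 1,2-bis(diphenylphosphino)ethane (5 mol %), toluene, 80 °C
Reagents that add atoms: none
Why: Isomerisation of an alpha,beta-epoxy ketone to the beta-diketone by zerovalent palladium under neutral conditions should move the oxygen to the ring carbon next to the side-chain carbon without acid or base that could epimerise that centre or expel the beta-alkoxy group.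

Step 10
Reactants: 13 (4S)-4-{2-[(2-methylbut-3-en-2-yl)oxy]propan-2-yl}-6-[(triethylsilyl)oxy]cyclohexane-1,3-dione
Product: 14 (S)-5-{2-[(2-methylbut-3-en-2-yl)oxy]propan-2-yl}-1,2,4-tris[(triethylsilyl)oxy]cyclohexa-1,3-diene
Conditions: Et3SiOTf (2.4 equiv), Et3N (4 equiv), CH2Cl2, −78 to 0 °C
Reagents that add atoms: triethylsilyl trifluoromethanesulfonate, CC[Si](CC)(CC)OS(=O)(=O)C(F)(F)F
Why: Twofold enol silylation of the 1,3-dione (soft enolisation with silyl triflate and amine) should give the tris(silyloxy)diene, the second proton being lost from the silyloxy-bearing carbon because the alternative is a shielded tertiary C–H beside a quaternary carbon whose removal would give a strained fully substituted enol ether.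

Step 11
Reactants: 14 (S)-5-{2-[(2-methylbut-3-en-2-yl)oxy]propan-2-yl}-1,2,4-tris[(triethylsilyl)oxy]cyclohexa-1,3-diene; 15 methyl propiolate
Product: 17 methyl (1S,4R,7S)-7-{2-[(2-methylbut-3-en-2-yl)oxy]propan-2-yl}-5-oxo-1,4-bis[(triethylsilyl)oxy]bicyclo[2.2.2]oct-2-ene-2-carboxylate, via cycloadduct 16 (not isolated)
Conditions: 15 (3 equiv), toluene, 70 °C; then Bu4NF (1.1 equiv), AcOH (1.5 equiv), THF, −40 °C
Reagents that add atoms: none
Why: Diels–Alder reaction of the electron-rich diene with the alkynoate, in which the propiolate beta carbon bonds to the diene terminus next to the internal silyloxy carbon (Danishefsky-type polarisation) and the dienophile approaches anti to the bulky side chain so that both bridgeheads follow from the existing centre, then cleavage of the silyl enol ether alone by buffered fluoride; the temperature is held low to avoid Alder–Rickert cycloreversion.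

Step 12
Reactants: 17 methyl (1S,4R,7S)-7-{2-[(2-methylbut-3-en-2-yl)oxy]propan-2-yl}-5-oxo-1,4-bis[(triethylsilyl)oxy]bicyclo[2.2.2]oct-2-ene-2-carboxylate
Product: 19 methyl (1S,4R,7S)-6-diazo-7-{2-[(2-methylbut-3-en-2-yl)oxy]propan-2-yl}-5-oxo-1,4-bis[(triethylsilyl)oxy]bicyclo[2.2.2]oct-2-ene-2-carboxylate, via trifluoroacetyl ketone 18 (not isolated)
Conditions: LiN(SiMe3)2, THF, −78 °C; CF3CO2CH2CF3; cold 0.5 M HCl work-up; then MeSO2N3, Et3N, H2O (1 equiv), MeCN, 23 °C
Reagents that add atoms: methanesulfonyl azide, CS(=O)(=O)N=[N+]=[N-]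
Why: Detrifluoroacetylative diazo transfer (Danheiser) suits a ketone whose only enolisable position is the methylene, the other alpha carbon being a bridgehead.

Step 13
Reactants: 19 methyl (1S,4R,7S)-6-diazo-7-{2-[(2-methylbut-3-en-2-yl)oxy]propan-2-yl}-5-oxo-1,4-bis[(triethylsilyl)oxy]bicyclo[2.2.2]oct-2-ene-2-carboxylate
Product: 21 methyl (1R,3R,6S,7S)-5,5-dimethyl-3-(3-methylbut-2-en-1-yl)-2-oxo-1,7-bis[(triethylsilyl)oxy]-4-oxatricyclo[4.3.1.0(3,7)]dec-8-ene-8-carboxylate, via oxonium ylide 20 (not isolated)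
Conditions: Rh2(OAc)4 (2 mol %), CH2Cl2, 23 °C, slow addition of 19
Reagents that add atoms: none
Why: Rh2(OAc)4 (divalent rhodium) should expel N2 from 19 to give an electrophilic carbenoid at the carbon alpha to the ketone, and the ether oxygen, which the Diels–Alder step has placed on the saturated bridge directly beside that carbon, adds to it to form cyclic oxonium ylide 20. The 1,1-dimethylallyl group then moves from oxygen to the ylide carbon by a concerted [2,3]-sigmatropic shift with allylic transposition and so arrives as prenyl; the closest known reaction is the rhodium- or copper-catalysed oxonium ylide formation and [2,3]-rearrangement of allyl ethers of alpha-diazo ketones used to make 2-allyl tetrahydrofuran-3-ones. The tetrahydrofuran closes in the ylide-forming event, by attack of the tethered lone pair on the carbenoid carbon through a five-membered transition state (5-exo with respect to the tether), normally the fastest intramolecular carbenoid pathway. The one new stereocentre, the quaternary carbon, is set by the ring: oxygen can only arrive from the side of the saturated bridge, so the prenyl group must enter on the face of the alkene bridge. The step needs ylide formation to outrun C–H insertion, Wolff rearrangement and carbonyl ylide formation, which the substrate secures by holding the ether oxygen eclipsed over the carbenoid carbon, by offering no hydrogen on either neighbour and by keeping the ester carbonyl rigidly out of reach. It also needs [2,3]- to outrun [1,2]-migration, which the unsubstituted allyl terminus favours and which is reinforced because a [1,2]-shift would have to join two quaternary carbons.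

Step 14
Reactants: 21 methyl (1R,3R,6S,7S)-5,5-dimethyl-3-(3-methylbut-2-en-1-yl)-2-oxo-1,7-bis[(triethylsilyl)oxy]-4-oxatricyclo[4.3.1.0(3,7)]dec-8-ene-8-carboxylate
Product: 22 (1R,3R,6S,7S)-5,5-dimethyl-3-(3-methylbut-2-en-1-yl)-2-oxo-1,7-bis[(triethylsilyl)oxy]-4-oxatricyclo[4.3.1.0(3,7)]dec-8-ene-8-carboxylic acid
Conditions: LiOH·H2O, THF/MeOH/H2O, 40 °C; then cold 0.5 M HCl to pH 4
Reagents that add atoms: lithium hydroxide, [Li+].[OH-]
Why: Saponification of the methyl ester; the cage ketone has no enolisable hydrogen and both tertiary hydroxyls are silylated, so neither epimerisation nor retro-aldol opening can occur.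

Step 15
Reactants: 23 2,6-dimethoxy-1,4-benzoquinone
Product: 24 2-hydroxy-6-methoxy-1,4-benzoquinone
Conditions: NaOH (1.05 equiv), H2O/THF, 0 °C; then HCl
Reagents that add atoms: sodium hydroxide, [Na+].[OH-]
Why: Addition–elimination of hydroxide at one methoxy-bearing quinone carbon (hydrolysis of a vinylogous ester) should stop after the first exchange because the hydroxyquinone is then present as its unreactive anion.

Step 16
Reactants: 24 2-hydroxy-6-methoxy-1,4-benzoquinone; 25 3-methylbut-2-enal
Product: 26 7-methoxy-2,2-dimethyl-2H-chromene-5,8-dione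
Conditions: ethylenediammonium diacetate (10 mol %), toluene, 80 °C
Reagents that add atoms: none
Why: Knoevenagel condensation at the nucleophilic ring carbon beside the hydroxyl and oxa-6π electrocyclisation of the resulting oxatriene (formal [3+3] annulation known for 2-hydroxy-1,4-quinones and enals) should fuse the dimethylpyran with its oxygen on the former hydroxyl carbon.

Step 17
Reactants: 26 7-methoxy-2,2-dimethyl-2H-chromene-5,8-dione
Product: 27 7-hydroxy-2,2-dimethyl-2H-chromene-5,8-dione
Conditions: NaOH (aq.), THF, 0 to 23 °C; then HCl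
Reagents that add atoms: sodium hydroxide, [Na+].[OH-]
Why: A second vinylogous ester hydrolysis frees the hydroxyl that is acylated later.

Step 18
Reactants: 27 7-hydroxy-2,2-dimethyl-2H-chromene-5,8-dione; 28 1-bromo-3-methylbut-2-ene
Product: 29 7-hydroxy-2,2-dimethyl-6-(3-methylbut-2-en-1-yl)-2H-chromene-5,8-dione
Conditions: 28, Et3N, NaI (cat.), DMSO, 23 to 45 °C
Reagents that add atoms: none
Why: C-alkylation of the 2-hydroxyquinone, a vinylogous acid, at its only free ring carbon, as in the preparation of lapachol from 2-hydroxy-1,4-naphthoquinone.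

Step 19
Reactants: 22 (1R,3R,6S,7S)-5,5-dimethyl-3-(3-methylbut-2-en-1-yl)-2-oxo-1,7-bis[(triethylsilyl)oxy]-4-oxatricyclo[4.3.1.0(3,7)]dec-8-ene-8-carboxylic acid; 29 7-hydroxy-2,2-dimethyl-6-(3-methylbut-2-en-1-yl)-2H-chromene-5,8-dione
Product: 31 2,2-dimethyl-6-(3-methylbut-2-en-1-yl)-5,8-dioxo-5,8-dihydro-2H-chromen-7-yl ester of acid 22, via acid chloride 30 (not isolated)
Conditions: 1-chloro-N,N,2-trimethylprop-1-en-1-amine (1.5 equiv), CH2Cl2, 0 to 23 °C; then 29, Et3N, 4-(dimethylamino)pyridine (cat.), 0 °C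
Reagents that add atoms: none
Why: Acid chloride formation under neutral conditions (Ghosez reagent) followed by O-acylation of the hydroxyquinone, whose hydroxyl is too poor a nucleophile for direct carbodiimide coupling with this hindered acid; C-acylation is excluded because the neighbouring ring carbon is substituted.

Step 20
Reactants: 31 2,2-dimethyl-6-(3-methylbut-2-en-1-yl)-5,8-dioxo-5,8-dihydro-2H-chromen-7-yl ester of acid 22
Product: 33 CNP0222516.1 (target), via diol 32 (not isolated)
Conditions: HF·pyridine, pyridine, THF, 0 to 23 °C; then (±)-camphor-10-sulfonic acid (10 mol %), CH2Cl2, 23 °C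
Reagents that add atoms: none
Why: Fluoride removes both tertiary silyl groups and the freed bridgehead hydroxyl should add to the acyloxy-bearing quinone carbon (intramolecular oxa-Michael addition, 6-exo, closing the dioxinone), after which acid-promoted ketonisation and ring–chain equilibration are expected to settle the spiro acylal carbon and the neighbouring prenyl-bearing carbon in the configuration of the target (remark 2).

**Compound list**

1 | ethyl 1,4-dioxaspiro[4.5]decane-8-carboxylate | CCOC(=O)C1CCC2(CC1)OCCO2 | starting material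
2 | methylmagnesium bromide, MeMgBr | C[Mg]Br | starting material
3 | 2-(1,4-dioxaspiro[4.5]decan-8-yl)propan-2-ol | CC(C)(O)C1CCC2(CC1)OCCO2 | intermediate
4 | 3-chloro-3-methylbut-1-yne | CC(C)(Cl)C#C | starting material
5 | 8-{2-[(2-methylbut-3-yn-2-yl)oxy]propan-2-yl}-1,4-dioxaspiro[4.5]decane | C#CC(C)(C)OC(C)(C)C1CCC2(CC1)OCCO2 | intermediate
6 | 4-{2-[(2-methylbut-3-yn-2-yl)oxy]propan-2-yl}cyclohexan-1-one | C#CC(C)(C)OC(C)(C)C1CCC(=O)CC1 | intermediate
7 | 4-{2-[(2-methylbut-3-en-2-yl)oxy]propan-2-yl}cyclohexan-1-one | C=CC(C)(C)OC(C)(C)C1CCC(=O)CC1 | intermediate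
8 | (R)-trimethyl[(4-{2-[(2-methylbut-3-en-2-yl)oxy]propan-2-yl}cyclohex-1-en-1-yl)oxy]silane | C=CC(C)(C)OC(C)(C)[C@H]1CC=C(O[Si](C)(C)C)CC1 | intermediate
9 | (R)-4-{2-[(2-methylbut-3-en-2-yl)oxy]propan-2-yl}cyclohex-2-en-1-one | C=CC(C)(C)OC(C)(C)[C@H]1C=CC(=O)CC1 | intermediate
10 | (R)-triethyl[(4-{2-[(2-methylbut-3-en-2-yl)oxy]propan-2-yl}cyclohexa-1,5-dien-1-yl)oxy]silane | C=CC(C)(C)OC(C)(C)[C@H]1C=CC(O[Si](CC)(CC)CC)=CC1 | intermediate (not isolated)
11 | (4R)-4-{2-[(2-methylbut-3-en-2-yl)oxy]propan-2-yl}-6-[(triethylsilyl)oxy]cyclohex-2-en-1-one, C6 epimers | C=CC(C)(C)OC(C)(C)[C@H]1C=CC(=O)C(O[Si](CC)(CC)CC)C1 | intermediate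
12 | (5R)-5-{2-[(2-methylbut-3-en-2-yl)oxy]propan-2-yl}-3-[(triethylsilyl)oxy]-7-oxabicyclo[4.1.0]heptan-2-one, epoxide and C3 centres unassigned | C=CC(C)(C)OC(C)(C)[C@@H]1CC(O[Si](CC)(CC)CC)C(=O)C2OC12 | intermediate
13 | (4S)-4-{2-[(2-methylbut-3-en-2-yl)oxy]propan-2-yl}-6-[(triethylsilyl)oxy]cyclohexane-1,3-dione, C6 epimers | C=CC(C)(C)OC(C)(C)[C@@H]1CC(O[Si](CC)(CC)CC)C(=O)CC1=O | intermediate
14 | (S)-5-{2-[(2-methylbut-3-en-2-yl)oxy]propan-2-yl}-1,2,4-tris[(triethylsilyl)oxy]cyclohexa-1,3-diene | C=CC(C)(C)OC(C)(C)[C@@H]1CC(O[Si](CC)(CC)CC)=C(O[Si](CC)(CC)CC)C=C1O[Si](CC)(CC)CC | intermediate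
15 | methyl propiolate (methyl prop-2-ynoate) | COC(=O)C#C | starting material
16 | methyl (1S,4R,7S)-7-{2-[(2-methylbut-3-en-2-yl)oxy]propan-2-yl}-1,4,5-tris[(triethylsilyl)oxy]bicyclo[2.2.2]octa-2,5-diene-2-carboxylate | COC(=O)C1=C[C@]2(O[Si](CC)(CC)CC)C[C@@H](C(C)(C)OC(C)(C)C=C)[C@@]1(O[Si](CC)(CC)CC)C=C2O[Si](CC)(CC)CC | intermediate (not isolated)
17 | methyl (1S,4R,7S)-7-{2-[(2-methylbut-3-en-2-yl)oxy]propan-2-yl}-5-oxo-1,4-bis[(triethylsilyl)oxy]bicyclo[2.2.2]oct-2-ene-2-carboxylate; side chain on the saturated bridge syn to the ketone bridge | COC(=O)C1=C[C@]2(O[Si](CC)(CC)CC)C[C@@H](C(C)(C)OC(C)(C)C=C)[C@@]1(O[Si](CC)(CC)CC)CC2=O | intermediate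
18 | 6-(trifluoroacetyl) derivative of 17 (C6 epimers and enol forms) | COC(=O)C1=C[C@]2(O[Si](CC)(CC)CC)C[C@@H](C(C)(C)OC(C)(C)C=C)[C@@]1(O[Si](CC)(CC)CC)C(C(=O)C(F)(F)F)C2=O | intermediate (not isolated)
19 | methyl (1S,4R,7S)-6-diazo-7-{2-[(2-methylbut-3-en-2-yl)oxy]propan-2-yl}-5-oxo-1,4-bis[(triethylsilyl)oxy]bicyclo[2.2.2]oct-2-ene-2-carboxylate | COC(=O)C1=C[C@]2(O[Si](CC)(CC)CC)C[C@@H](C(C)(C)OC(C)(C)C=C)[C@@]1(O[Si](CC)(CC)CC)C(=[N+]=[N-])C2=O | intermediate (key-step precursor)
20 | cyclic oxonium ylide: tetrahydrofuran oxygen carrying the 1,1-dimethylallyl group, carbanion alpha to the ketone | COC(=O)C1=C[C@]3(O[Si](CC)(CC)CC)C[C@H]4C(C)(C)[O+](C(C)(C)C=C)[C-](C3=O)[C@@]14O[Si](CC)(CC)CC | intermediate (not isolated)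
21 | methyl (1R,3R,6S,7S)-5,5-dimethyl-3-(3-methylbut-2-en-1-yl)-2-oxo-1,7-bis[(triethylsilyl)oxy]-4-oxatricyclo[4.3.1.0(3,7)]dec-8-ene-8-carboxylate | COC(=O)C1=C[C@]3(O[Si](CC)(CC)CC)C[C@H]4C(C)(C)O[C@@](CC=C(C)C)(C3=O)[C@@]14O[Si](CC)(CC)CC | intermediate (key-step product)
22 | (1R,3R,6S,7S)-5,5-dimethyl-3-(3-methylbut-2-en-1-yl)-2-oxo-1,7-bis[(triethylsilyl)oxy]-4-oxatricyclo[4.3.1.0(3,7)]dec-8-ene-8-carboxylic acid | OC(=O)C1=C[C@]3(O[Si](CC)(CC)CC)C[C@H]4C(C)(C)O[C@@](CC=C(C)C)(C3=O)[C@@]14O[Si](CC)(CC)CC | intermediate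
23 | 2,6-dimethoxy-1,4-benzoquinone | COC1=CC(=O)C=C(OC)C1=O | starting material
24 | 2-hydroxy-6-methoxy-1,4-benzoquinone | COC1=CC(=O)C=C(O)C1=O | intermediate
25 | 3-methylbut-2-enal | CC(C)=CC=O | starting material
26 | 7-methoxy-2,2-dimethyl-2H-chromene-5,8-dione | COC1=CC(=O)C2=C(OC(C)(C)C=C2)C1=O | intermediate
27 | 7-hydroxy-2,2-dimethyl-2H-chromene-5,8-dione | OC1=CC(=O)C2=C(OC(C)(C)C=C2)C1=O | intermediate
28 | 1-bromo-3-methylbut-2-ene | CC(C)=CCBr | starting material
29 | 7-hydroxy-2,2-dimethyl-6-(3-methylbut-2-en-1-yl)-2H-chromene-5,8-dione | CC(C)=CCC1=C(O)C(=O)C2=C(C=CC(C)(C)O2)C1=O | intermediate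
30 | acid chloride of 22 (8-carbonyl chloride) | ClC(=O)C1=C[C@]3(O[Si](CC)(CC)CC)C[C@H]4C(C)(C)O[C@@](CC=C(C)C)(C3=O)[C@@]14O[Si](CC)(CC)CC | intermediate (not isolated)
31 | 2,2-dimethyl-6-(3-methylbut-2-en-1-yl)-5,8-dioxo-5,8-dihydro-2H-chromen-7-yl ester of acid 22 | CC(C)=CCC1=C(OC(=O)C2=C[C@]4(O[Si](CC)(CC)CC)C[C@H]5C(C)(C)O[C@@](CC=C(C)C)(C4=O)[C@@]25O[Si](CC)(CC)CC)C(=O)C2=C(C=CC(C)(C)O2)C1=O | intermediate
32 | 1,7-dihydroxy analogue of 31 (both silyl groups removed) | CC(C)=CCC1=C(OC(=O)C2=C[C@]4(O)C[C@H]5C(C)(C)O[C@@](CC=C(C)C)(C4=O)[C@@]25O)C(=O)C2=C(C=CC(C)(C)O2)C1=O | intermediate (not isolated)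
33 | CNP0222516.1: spiro acylal joining the caged 4-oxatricyclo[4.3.1.0(3,7)]decenone through a 1,3-dioxin-4-one to the prenylated pyrano-cyclohexenedione ring A | CC(C)=CC[C@H]1C(=O)C2=C(OC(C)(C)C=C2)C(=O)[C@@]12OC(=O)C1=C[C@]3(O)C[C@H]4C(C)(C)O[C@@](CC=C(C)C)(C3=O)[C@@]14O2 | target

**Count and risks**

Total step count: 20. Longest linear sequence: 16 steps (steps 1 to 14, then 19 and 20); steps 15 to 18 are the four-step quinone branch.

Steps most likely to fail:

Step 13. The carbenoid may be diverted into C–H insertion at the geminal methyl groups, or the oxonium ylide may fragment to an allyl cation–enolate pair that recombines on oxygen. The fallback builds the same two bonds one after the other and sets out from ketone 17. Brief exposure to CF3CO2H in CH2Cl2 at 0 °C should ionise only the tertiary allylic C–O bond and give methyl (1S,4R,7S)-7-(2-hydroxypropan-2-yl)-5-oxo-1,4-bis[(triethylsilyl)oxy]bicyclo[2.2.2]oct-2-ene-2-carboxylate F3. Diazo transfer as in step 12 (LiN(SiMe3)2 and CF3CO2CH2CF3 to the trifluoroacetyl ketone F4, then MeSO2N3 and Et3N) gives the hydroxy diazo ketone F5. Rh2(OAc)4 then closes the tetrahydrofuran by intramolecular O–H insertion to give the tetrahydrofuranone cage F6, which has hydrogen where the prenyl group belongs. Deprotonation with KN(SiMe3)2 and C-alkylation of the enolate with 28 on its only open face, that of the alkene bridge, comes back to the route at 21.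

Step 2. Capture of the allenylidene by a hindered tertiary alkoxide may lose out to carbene oligomerisation and to allenyl ether formation. The fallback replaces carbene capture by capture of a stabilised cation and sets out from alcohol 3. 2-Methylbut-3-yn-2-ol is complexed with Co2(CO)8 (zerovalent cobalt) to give hexacarbonyl[μ-(2-methylbut-3-yn-2-ol)]dicobalt F1. BF3·OEt2 in CH2Cl2 at −40 °C ionises it to the cobalt-stabilised propargylic cation (Nicholas reaction), which 3 should capture to give the Co2(CO)6 complex of the di-tertiary ether F2. Ce(NH4)2(NO3)6 (tetravalent cerium) in acetone at 0 °C removes the metal and comes back to the route at 5.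

Step 20. The activated quinone ester may be lost to fluoride or water before ring closure, or the two ring A centres may not equilibrate cleanly. The fallback reverses the order in which the two acylal C–O bonds form and sets out from acid 22 and quinone 29. HF·pyridine converts 22 into the 1,7-dihydroxy acid F7, and MeI with K2CO3 in acetone converts 29 into 7-methoxy-2,2-dimethyl-6-(3-methylbut-2-en-1-yl)-2H-chromene-5,8-dione F8. Heating F7 and F8 with camphor-10-sulfonic acid and 4 Å molecular sieves in benzene at 50 °C should exchange the vinylogous ester methoxy group for the bridgehead hydroxyl by addition–elimination. The carboxylic acid then adds to the same quinone carbon, methanol is taken up by the sieves, and equilibration comes back to the route at 33.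

**Further compounds**

F1 | step 2 | hexacarbonyl[μ-(2-methylbut-3-yn-2-ol)]dicobalt, Co2(CO)6 complex of the alkynol | CC(C)(O)C#C.[Co].[Co].[C-]#[O+].[C-]#[O+].[C-]#[O+].[C-]#[O+].[C-]#[O+].[C-]#[O+]
F2 | step 2 | Co2(CO)6 complex of 8-{2-[(2-methylbut-3-yn-2-yl)oxy]propan-2-yl}-1,4-dioxaspiro[4.5]decane | C#CC(C)(C)OC(C)(C)C1CCC2(CC1)OCCO2.[Co].[Co].[C-]#[O+].[C-]#[O+].[C-]#[O+].[C-]#[O+].[C-]#[O+].[C-]#[O+]
F3 | step 13 | methyl (1S,4R,7S)-7-(2-hydroxypropan-2-yl)-5-oxo-1,4-bis[(triethylsilyl)oxy]bicyclo[2.2.2]oct-2-ene-2-carboxylate | COC(=O)C1=C[C@]2(O[Si](CC)(CC)CC)C[C@@H](C(C)(C)O)[C@@]1(O[Si](CC)(CC)CC)CC2=O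
F4 | step 13 | 6-(trifluoroacetyl) derivative of F3 | COC(=O)C1=C[C@]2(O[Si](CC)(CC)CC)C[C@@H](C(C)(C)O)[C@@]1(O[Si](CC)(CC)CC)C(C(=O)C(F)(F)F)C2=O
F5 | step 13 | methyl (1S,4R,7S)-6-diazo-7-(2-hydroxypropan-2-yl)-5-oxo-1,4-bis[(triethylsilyl)oxy]bicyclo[2.2.2]oct-2-ene-2-carboxylate | COC(=O)C1=C[C@]2(O[Si](CC)(CC)CC)C[C@@H](C(C)(C)O)[C@@]1(O[Si](CC)(CC)CC)C(=[N+]=[N-])C2=O
F6 | step 13 | methyl (1R,3R,6S,7S)-5,5-dimethyl-2-oxo-1,7-bis[(triethylsilyl)oxy]-4-oxatricyclo[4.3.1.0(3,7)]dec-8-ene-8-carboxylate | COC(=O)C1=C[C@]3(O[Si](CC)(CC)CC)C[C@H]4C(C)(C)O[C@@H](C3=O)[C@@]14O[Si](CC)(CC)CC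
F7 | step 20 | 1,7-dihydroxy acid from 22 (both silyl groups removed) | OC(=O)C1=C[C@]3(O)C[C@H]4C(C)(C)O[C@@](CC=C(C)C)(C3=O)[C@@]14O
F8 | step 20 | 7-methoxy-2,2-dimethyl-6-(3-methylbut-2-en-1-yl)-2H-chromene-5,8-dione | CC(C)=CCC1=C(OC)C(=O)C2=C(C=CC(C)(C)O2)C1=O
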